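The examiner lays down two earlier runs and two new flasks of J, closed, stirred and held at one temperature, and asks what leads at the end of each.

| flask | J | remark | time |
|---|---|---|---|
| dawn | 0.12 M | run made earlier |  |
| winter | 0.19 M | run made earlier |  |
| Thursday's | 0.25 M |  | 80 min |
| Friday's | 0.25 M |  | 200 min |

- dawn (time / min: Z / %, Q / %, J / %): 4.00: 0, 9.8, 80.5; 12.0: 3.2, 19.8, 59.0; 25.0: 11.1, 28.8, 45.0; 40.0: 18.0, 29.4, 35.4; 50.0: 22.7, 30.4, 32.5; 60.0: 26.7, 29.3, 28.1
- winter (time / min: Z / %, Q / %, J / %): 4.00: 0.2, 9.3, 82.0; 12.0: 2.9, 22.6, 60.5; 25.0: 9.2, 29.3, 45.2; 40.0: 18.6, 29.7, 35.7; 50.0: 23.0, 30.9, 30.6; 60.0: 26.6, 29.8, 28.6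

(standard deviation of a reading: 1 percentage point)

1. which of these there is most of at the end, counted by the J in it, Thursday's (Z / Q / J)
2. which of these there is most of at the end, counted by the J in it, Friday's (Z / Q / J)
3. how much there is at the end of the one of these that leads, in percent of the J charged: Thursday's
4. how much there is at the end of the one of these that leads, in percent of the J charged: Friday's

- candidate steps: J <-> Q; Q <-> Z; J <-> L
- a reading of J is of its free form alone

Does the charge matter? No, as far as these runs show: it rose by a factor of 1.58, yet J at 25.0 min reads 45.0 % and 45.2 %. So I call the runs first order, average them, and apply their fractions of the charge to 0.25 M.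

Is Z slowing? The readings say so, within their scatter. Its pace is 0.00543 min⁻¹ from 25.0 min to 40.0 min, then 0.00418 min⁻¹ up to 60.0 min, so it falls across the 17.5 min between the middles of those stretches.

And in logarithms? If the gap to Z's end value shrinks exponentially, the pace shrinks with it, which gives 153 min. This is the decade time, the minutes in which that gap shrinks by a factor of 10: a relaxation time counted in powers of ten.

How firm is it? Not very. Each pace rests on a gain near 8.36 %, and a reading scatters by 1 percentage point, so I hold it no better than a factor of 2.

Where does Z go? At 50.0 min the gap is the pace times the decade time over ln(10), or 27.7 %. Z reads 22.9 % there, so it ends near 50.6 %.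

Your answer? I reckon Z at 32.9 % in Thursday's flask and 47.7 % in Friday's. Both stand above Q's last reading of 29.8 %, so Z leads both.

The forecast also names Z, with 32.5 % (30.5 % to 35 %) for Thursday's and 43 % (37 % to 50 %) for Friday's, and it calls its estimate for the step from Q to Z “poorly defined”; its Friday figure is lower than mine.

Z leads with 35.9 % in Thursday's flask and 52.8 % in Friday's.

    J ⇌ Q (K = 1.80, k = 5.00 × 10⁻⁴ s⁻¹)
    Q ⇌ Z (K = 2.20, k = 4.10 × 10⁻⁴ s⁻¹)
    J ⇌ L (K = 0.360, k = 4.30 × 10⁻⁴ s⁻¹)

At 2000 min Friday's flask holds Z 55.6 %. Taking that as Z's end value, the gap in Thursday's flask at 80 min is 19.7 %. Carried 120 min forward at the decade time of 153 min, that gap becomes 3.23 %, which puts Z at 52.4 % in Friday's flask beside the 52.8 % it holds. Carried 40.0 min forward, the same gap puts Z at 44.8 %, and Friday's flask stopped at 120 min holds 45.2 %.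

Readings and results come from a simulation from invented constants; scatter was added.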